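**Strategy.** The ten-membered carbocycle (chroman C2 and C3 plus side-ring carbons C1′–C8′, numbered from C3: C3′ carries the exocyclic methylene, C4′=C5′ is the Z-alkene, C6′ the carbinol-bearing stereocentre) is cut at C4′=C5′. Its C3′(=CH2)–C4′=C5′ diene is the retron of an enyne metathesis: a but-3-ynyl arm on C3 and the C6′ vinyl group on the C2 arm of a fully functionalised chroman are joined by Ru catalysis, creating ring, exocyclic methylene and Z-alkene at once. The precursor, an open-armed 6,8-diformyl-5,7-dihydroxychroman, is built from 5,7-dihydroxycoumarin with all four stereocentres already set.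

Key step: step 14

Remark on the chemistry: the target is read from its SMILES as the (2R,3S,4R,6′R) isomer with a 4′Z double bond (chroman numbering for the heterocycle, primed locants as above); isobutyl is written as 2-methylpropyl.

**Step 1**
Reactants: 1 5,7-dihydroxy-2H-chromen-2-one (5,7-dihydroxycoumarin)
Product: 2 5,7-bis(methoxymethoxy)-2H-chromen-2-one
Conditions: MOMCl (2.5 equiv), i-Pr2NEt, CH2Cl2, 0 °C → rt
Reagents that add atoms: chloromethyl methyl ether, COCCl
Why: Base-mediated O-alkylation (MOM protection) of both phenols; the MOM ethers should survive the organometallic steps and later direct ortho-lithiation.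

**Step 2**
Reactants: 2 5,7-bis(methoxymethoxy)-2H-chromen-2-one
Product: 3 (4R)-5,7-bis(methoxymethoxy)-4-(2-methylpropyl)chroman-2-one
Conditions: i-BuMgBr (1.5 equiv), CuBr·SMe2 (5 mol%), reversed Josiphos-type ferrocenyl diphosphine (6 mol%, enantiomer that gives 4R), t-BuOMe/CH2Cl2, −72 °C; aq. NH4Cl at −72 °C
Reagents that add atoms: isobutylmagnesium bromide, CC(C)C[Mg]Br
Why: Copper-catalysed asymmetric conjugate addition of a Grignard reagent to a coumarin (a known substrate class for this catalysis); the chiral Cu–diphosphine complex differentiates the enantiofaces of C3=C4 and sets C4 (R).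

**Step 3**
Reactants: 3 (4R)-5,7-bis(methoxymethoxy)-4-(2-methylpropyl)chroman-2-one; 4 (4-iodobut-1-yn-1-yl)trimethylsilane
Product: 6 (3R,4R)-5,7-bis(methoxymethoxy)-4-(2-methylpropyl)-3-[4-(trimethylsilyl)but-3-yn-1-yl]chroman-2-one (3,4-trans), via lithium enolate 5 (not isolated)
Conditions: LiHMDS, THF, −78 °C; then 4, DMPU, −78 → −40 °C
Reagents that add atoms: none
Why: Lactone enolate alkylation: the C4 isobutyl group, held pseudo-axial by the peri 5-OMOM group, blocks one face of enolate 5, so the primary iodide enters anti and C3 is formed 3,4-trans (3R), which is corrected in step 4.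

**Step 4**
Reactants: 6 (3R,4R)-trans lactone
Product: 8 (3S,4R)-5,7-bis(methoxymethoxy)-4-(2-methylpropyl)-3-[4-(trimethylsilyl)but-3-yn-1-yl]chroman-2-one (3,4-cis), via lithium enolate 7 (not isolated)
Conditions: LDA, THF, −78 °C; then 2,6-di-tert-butyl-4-methylphenol, −78 °C
Reagents that add atoms: none
Why: Deprotonation/kinetic reprotonation (contra-thermodynamic epimerisation): the bulky phenol should deliver the proton to C3 of enolate 7 anti to the axial isobutyl group, so the side arm ends cis to isobutyl and C3 becomes S.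

**Step 5**
Reactants: 8 (3S,4R)-cis lactone
Product: 9 (3S,4R)-2-methyl-5,7-bis(methoxymethoxy)-4-(2-methylpropyl)-3-[4-(trimethylsilyl)but-3-yn-1-yl]chroman-2-ol (hemiketal, both C2 epimers)
Conditions: MeLi, CeCl3, THF, −78 °C; H2O quench at −78 °C
Reagents that add atoms: methyllithium, [Li]C
Why: Single addition of an organocerium reagent to a lactone gives the cyclic hemiketal (tetrahedral alkoxide stable at −78 °C, weakly basic reagent does not enolise C3); C2 is left unassigned because it is ionised in step 6.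

**Step 6**
Reactants: 9 hemiketal
Product: 10 (2R,3S,4R)-2-allyl-2-methyl-5,7-bis(methoxymethoxy)-4-(2-methylpropyl)-3-[4-(trimethylsilyl)but-3-yn-1-yl]chroman
Conditions: allylSiMe3 (3 equiv), BF3·OEt2, CH2Cl2, −78 °C, short reaction time; Et3N quench
Reagents that add atoms: allyltrimethylsilane, C=CC[Si](C)(C)C
Why: Hosomi–Sakurai allylation of the 2-methylchroman-2-ylium (oxocarbenium) ion: allyl should add to the face anti to the cis C3 and C4 substituents, setting quaternary C2 (R) with the new arm trans to the C3 arm and methyl cis to it.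

**Step 7**
Reactants: 10 2-allyl chroman
Product: 12 3-[(2R,3S,4R)-2-methyl-5,7-bis(methoxymethoxy)-4-(2-methylpropyl)-3-[4-(trimethylsilyl)but-3-yn-1-yl]chroman-2-yl]propan-1-ol, via B-alkyl-9-BBN adduct 11 (not isolated)
Conditions: 9-BBN, THF, 0 °C → rt; then H2O2, aq. NaHCO3, 0 °C
Reagents that add atoms: hydrogen peroxide, OO
Why: Hydroboration–oxidation: 9-BBN adds anti-Markovnikov to the monosubstituted alkene only (the silylated internal alkyne is much slower), and buffered oxidation keeps the C-silyl group.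

**Step 8**
Reactants: 12 primary alcohol
Product: 13 3-[(2R,3S,4R)-2-methyl-5,7-bis(methoxymethoxy)-4-(2-methylpropyl)-3-[4-(trimethylsilyl)but-3-yn-1-yl]chroman-2-yl]propanal
Conditions: Dess–Martin periodinane, NaHCO3, CH2Cl2, rt
Reagents that add atoms: none
Why: Dess–Martin oxidation of the primary alcohol to the aldehyde under buffered conditions; no stereocentre is α to the new carbonyl.

**Step 9**
Reactants: 13 aldehyde
Product: 14 (2R,3S,4R)-2-methyl-2-(4-methylpent-3-en-1-yl)-5,7-bis(methoxymethoxy)-4-(2-methylpropyl)-3-[4-(trimethylsilyl)but-3-yn-1-yl]chroman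
Conditions: i-PrPPh3+ I−, n-BuLi, THF, 0 °C; then 13, −78 °C → rt
Reagents that add atoms: isopropyltriphenylphosphonium iodide, CC(C)[P+](c1ccccc1)(c1ccccc1)c1ccccc1.[I-]
Why: Wittig olefination with the non-stabilised isopropylidene ylide gives the trisubstituted alkene, which has no E/Z issue.

**Step 10**
Reactants: 14 trisubstituted alkene
Product: 15 (2R,3S,4R)-2-{2-[(2R)-3,3-dimethyloxiran-2-yl]ethyl}-2-methyl-5,7-bis(methoxymethoxy)-4-(2-methylpropyl)-3-[4-(trimethylsilyl)but-3-yn-1-yl]chroman
Conditions: D-fructose-derived Shi ketone (30 mol%), Oxone, K2CO3, Bu4NHSO4, MeCN/dimethoxymethane–aq. buffer (pH 10.5), 0 °C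
Reagents that add atoms: Oxone (potassium peroxymonosulfate), [K+].OOS(=O)(=O)[O-]
Why: Shi asymmetric epoxidation: the chiral dioxirane should epoxidise the electron-rich trisubstituted alkene through the spiro transition state and set the (R) oxirane CH carbon by reagent control, independent of the remote chroman centres.

**Step 11**
Reactants: 15 epoxide
Product: 16 (3R)-2-methyl-3-{2-[(2R,3S,4R)-2-methyl-5,7-bis(methoxymethoxy)-4-(2-methylpropyl)-3-[4-(trimethylsilyl)but-3-yn-1-yl]chroman-2-yl]ethyl}pent-4-en-2-ol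
Conditions: vinylMgBr (4 equiv), CuI (20 mol%), THF, −20 °C → rt
Reagents that add atoms: vinylmagnesium bromide, C=C[Mg]Br
Why: Copper-catalysed Grignard opening of the epoxide (SN2): vinyl attacks the less substituted oxirane carbon with inversion, giving the tertiary alcohol and C6′ (R) bearing the vinyl group.

**Step 12**
Reactants: 16 tertiary alcohol
Product: 18 (2R,3S,4R)-2-[(3R)-3-(2-hydroxypropan-2-yl)pent-4-en-1-yl]-2-methyl-5,7-bis(methoxymethoxy)-4-(2-methylpropyl)-3-[4-(trimethylsilyl)but-3-yn-1-yl]chroman-6,8-dicarbaldehyde, via lithium hemiaminal alkoxide 17 (not isolated)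
Conditions: s-BuLi (2.2 equiv), TMEDA, THF, −78 °C; DMF (1.05 equiv); then s-BuLi (1.5 equiv), −78 → −40 °C; DMF (excess); aq. NH4Cl
Reagents that add atoms: N,N-dimethylformamide, CN(C)C=O
Why: Iterative directed ortho-metalation/formylation: C6 (between two OMOM groups) is lithiated and formylated first, the lithium α-aminoalkoxide 17 masks that aldehyde in situ, and C8 (between OMOM and the ring oxygen) is then lithiated and formylated; the alcohol is carried as its alkoxide and the alkyne as its C-silyl derivative.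

**Step 13**
Reactants: 18 bis-MOM dialdehyde
Product: 20 (2R,3S,4R)-3-(but-3-yn-1-yl)-5,7-dihydroxy-2-[(3R)-3-(2-hydroxypropan-2-yl)pent-4-en-1-yl]-2-methyl-4-(2-methylpropyl)chroman-6,8-dicarbaldehyde, via desilylated bis-MOM ether 19 (not isolated)
Conditions: K2CO3, MeOH, rt; then 3 M HCl, MeOH–THF, rt
Reagents that add atoms: none
Why: Methanolysis of the alkynyl C–Si bond followed by acid-catalysed acetal exchange of the MOM ethers (fast for MOM groups ortho to a formyl group) should free the terminal alkyne and both phenols without touching the tertiary homoallylic alcohol.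

**Step 14**
Reactants: 20 enyne
Product: 22 target CNP0479784.1, via triene 21 (not isolated)
Conditions: Grubbs II (10 mol%), ethylene (1 atm), CH2Cl2, rt; then Ar purge, toluene (1 mM), Hoveyda–Grubbs II (10 mol%), 80 °C
Reagents that add atoms: ethylene, C=C
Why: The Ru methylidene formed under ethylene adds to the terminal alkyne of 20 (ruthenacyclobutene, then vinylcarbene) and is released by ethylene as the 2-substituted butadiene 21; after the purge, the alkylidene on the diene vinyl terminus or on the C6′ vinyl group closes the ring through a ruthenacyclobutane with loss of ethylene. The closest known reactions are ethylene-promoted enyne cross-metathesis followed by macrocyclic diene–ene ring-closing metathesis, together an endo-mode ring-closing enyne metathesis. The ten-membered carbocycle closes at C4′=C5′ by ring-closing olefin metathesis, endo with respect to the former alkyne, whose two carbons become C3′ and C4′. No stereocentre is formed; the Z geometry should be controlled by ring strain, because the E-alkene in a cyclodecene is the more strained isomer and so is the metallacycle leading to it, so kinetic and thermodynamic preference coincide. The step needs endo over exo closure and cyclisation over oligomerisation: pre-forming the diene with ethylene removes the exo pathway (the 1,1-disubstituted C3′=CH2 is unreactive), and the trans-diequatorial C2/C3 arms on the rigid chroman with its quaternary C2 pre-organise the chain ends at high dilution. The hydrogen-bonded o-formylphenols, the tertiary alcohol and the four existing stereocentres should be untouched by the Ru catalysts.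

**Compound list**

1 | 5,7-dihydroxy-2H-chromen-2-one | O=C1C=Cc2c(O)cc(O)cc2O1 | starting material
2 | 5,7-bis(methoxymethoxy)-2H-chromen-2-one | O=C1C=Cc2c(OCOC)cc(OCOC)cc2O1 | intermediate
3 | (4R)-5,7-bis(methoxymethoxy)-4-(2-methylpropyl)chroman-2-one | O=C1Oc2cc(OCOC)cc(OCOC)c2[C@H](CC(C)C)C1 | intermediate
4 | (4-iodobut-1-yn-1-yl)trimethylsilane | C[Si](C)(C)C#CCCI | starting material
5 | lithium enolate of 3 | [Li]OC1=C[C@@H](CC(C)C)c2c(OCOC)cc(OCOC)cc2O1 | intermediate (not isolated)
6 | (3R,4R)-5,7-bis(methoxymethoxy)-4-(2-methylpropyl)-3-[4-(trimethylsilyl)but-3-yn-1-yl]chroman-2-one | O=C1Oc2cc(OCOC)cc(OCOC)c2[C@H](CC(C)C)[C@H]1CCC#C[Si](C)(C)C | intermediate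
7 | lithium enolate of 6 | [Li]OC1=C(CCC#C[Si](C)(C)C)[C@@H](CC(C)C)c2c(OCOC)cc(OCOC)cc2O1 | intermediate (not isolated)
8 | (3S,4R)-5,7-bis(methoxymethoxy)-4-(2-methylpropyl)-3-[4-(trimethylsilyl)but-3-yn-1-yl]chroman-2-one | O=C1Oc2cc(OCOC)cc(OCOC)c2[C@H](CC(C)C)[C@@H]1CCC#C[Si](C)(C)C | intermediate
9 | (3S,4R)-2-methyl-5,7-bis(methoxymethoxy)-4-(2-methylpropyl)-3-[4-(trimethylsilyl)but-3-yn-1-yl]chroman-2-ol (C2 epimers) | CC1(O)Oc2cc(OCOC)cc(OCOC)c2[C@H](CC(C)C)[C@@H]1CCC#C[Si](C)(C)C | intermediate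
10 | (2R,3S,4R)-2-allyl-2-methyl-5,7-bis(methoxymethoxy)-4-(2-methylpropyl)-3-[4-(trimethylsilyl)but-3-yn-1-yl]chroman | C=CC[C@@]1(C)Oc2cc(OCOC)cc(OCOC)c2[C@H](CC(C)C)[C@@H]1CCC#C[Si](C)(C)C | intermediate
11 | B-alkyl-9-BBN adduct of 10 (9-[3-(chroman-2-yl)propyl]-9-borabicyclo[3.3.1]nonane) | C1CCC2CCCC1B2CCC[C@@]1(C)Oc2cc(OCOC)cc(OCOC)c2[C@H](CC(C)C)[C@@H]1CCC#C[Si](C)(C)C | intermediate (not isolated)
12 | 3-[(2R,3S,4R)-2-methyl-5,7-bis(methoxymethoxy)-4-(2-methylpropyl)-3-[4-(trimethylsilyl)but-3-yn-1-yl]chroman-2-yl]propan-1-ol | OCCC[C@@]1(C)Oc2cc(OCOC)cc(OCOC)c2[C@H](CC(C)C)[C@@H]1CCC#C[Si](C)(C)C | intermediate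
13 | 3-[(2R,3S,4R)-2-methyl-5,7-bis(methoxymethoxy)-4-(2-methylpropyl)-3-[4-(trimethylsilyl)but-3-yn-1-yl]chroman-2-yl]propanal | O=CCC[C@@]1(C)Oc2cc(OCOC)cc(OCOC)c2[C@H](CC(C)C)[C@@H]1CCC#C[Si](C)(C)C | intermediate
14 | (2R,3S,4R)-2-methyl-2-(4-methylpent-3-en-1-yl)-5,7-bis(methoxymethoxy)-4-(2-methylpropyl)-3-[4-(trimethylsilyl)but-3-yn-1-yl]chroman | CC(C)=CCC[C@@]1(C)Oc2cc(OCOC)cc(OCOC)c2[C@H](CC(C)C)[C@@H]1CCC#C[Si](C)(C)C | intermediate
15 | (2R,3S,4R)-2-{2-[(2R)-3,3-dimethyloxiran-2-yl]ethyl}-2-methyl-5,7-bis(methoxymethoxy)-4-(2-methylpropyl)-3-[4-(trimethylsilyl)but-3-yn-1-yl]chroman | CC1(C)O[C@@H]1CC[C@@]1(C)Oc2cc(OCOC)cc(OCOC)c2[C@H](CC(C)C)[C@@H]1CCC#C[Si](C)(C)C | intermediate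
16 | (3R)-2-methyl-3-{2-[(2R,3S,4R)-2-methyl-5,7-bis(methoxymethoxy)-4-(2-methylpropyl)-3-[4-(trimethylsilyl)but-3-yn-1-yl]chroman-2-yl]ethyl}pent-4-en-2-ol | C=C[C@H](C(C)(C)O)CC[C@@]1(C)Oc2cc(OCOC)cc(OCOC)c2[C@H](CC(C)C)[C@@H]1CCC#C[Si](C)(C)C | intermediate
17 | C6 mono-adduct of 16 with DMF (lithium α-(dimethylamino)alkoxide, tertiary lithium alkoxide) | C=C[C@H](C(C)(C)O[Li])CC[C@@]1(C)Oc2cc(OCOC)c(C(O[Li])N(C)C)c(OCOC)c2[C@H](CC(C)C)[C@@H]1CCC#C[Si](C)(C)C | intermediate (not isolated)
18 | (2R,3S,4R)-2-[(3R)-3-(2-hydroxypropan-2-yl)pent-4-en-1-yl]-2-methyl-5,7-bis(methoxymethoxy)-4-(2-methylpropyl)-3-[4-(trimethylsilyl)but-3-yn-1-yl]chroman-6,8-dicarbaldehyde | C=C[C@H](C(C)(C)O)CC[C@@]1(C)Oc2c(C=O)c(OCOC)c(C=O)c(OCOC)c2[C@H](CC(C)C)[C@@H]1CCC#C[Si](C)(C)C | intermediate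
19 | (2R,3S,4R)-3-(but-3-yn-1-yl)-2-[(3R)-3-(2-hydroxypropan-2-yl)pent-4-en-1-yl]-2-methyl-5,7-bis(methoxymethoxy)-4-(2-methylpropyl)chroman-6,8-dicarbaldehyde | C=C[C@H](C(C)(C)O)CC[C@@]1(C)Oc2c(C=O)c(OCOC)c(C=O)c(OCOC)c2[C@H](CC(C)C)[C@@H]1CCC#C | intermediate (not isolated)
20 | (2R,3S,4R)-3-(but-3-yn-1-yl)-5,7-dihydroxy-2-[(3R)-3-(2-hydroxypropan-2-yl)pent-4-en-1-yl]-2-methyl-4-(2-methylpropyl)chroman-6,8-dicarbaldehyde | C=C[C@H](C(C)(C)O)CC[C@@]1(C)Oc2c(C=O)c(O)c(C=O)c(O)c2[C@H](CC(C)C)[C@@H]1CCC#C | intermediate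
21 | (2R,3S,4R)-5,7-dihydroxy-2-[(3R)-3-(2-hydroxypropan-2-yl)pent-4-en-1-yl]-2-methyl-3-(3-methylidenepent-4-en-1-yl)-4-(2-methylpropyl)chroman-6,8-dicarbaldehyde | C=C[C@H](C(C)(C)O)CC[C@@]1(C)Oc2c(C=O)c(O)c(C=O)c(O)c2[C@H](CC(C)C)[C@@H]1CCC(=C)C=C | intermediate (not isolated)
22 | CNP0479784.1, (2R,3S,4R,6′R,4′Z) ten-membered-ring-fused 6,8-diformyl-5,7-dihydroxychroman | C=C1/C=C\[C@H](C(C)(C)O)CC[C@@]2(C)Oc3c(C=O)c(O)c(C=O)c(O)c3[C@H](CC(C)C)[C@@H]2CC1 | target

**Step count.** Total: 14 steps. Longest linear sequence: 14 steps (1 → 22).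

**Steps most likely to fail**

Step 14. Intermolecular metathesis (oligomerisation) may outcompete closure of the strained ten-membered ring, the chelating o-formylphenols may slow the catalyst, and geometry control by ring strain may be incomplete. The fallback sets out from 18 and comes back at 22. Compound 18 is only desilylated (K2CO3, MeOH) and the bis-MOM ether 19 is isolated. Ethylene cross-enyne metathesis (Grubbs II, ethylene, CH2Cl2) then gives the isolated bis-MOM triene F1. F1 is closed under kinetic, catalyst-controlled Z-selectivity with a cyclometalated Z-selective ruthenium catalyst (slow addition, 0.5 mM, 40 °C, static vacuum) to the bis-MOM macrocycle F2. Mild acetal exchange (PPTS, MeOH, 40 °C) then removes the MOM groups to give 22. Ring closure is thus moved onto the non-chelating protected substrate, and the alkene geometry is set by the catalyst instead of by ring strain.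

Step 12. The second ortho-lithiation may be incomplete, or s-BuLi may deprotonate the propargylic position or attack the masked aldehyde. The fallback sets out from 16 and comes back at 20. Compound 16 is first desilylated and freed from both MOM groups (K2CO3, MeOH; then HCl, MeOH–THF) to the dihydroxy enyne F3. Both formyl groups are then introduced without organolithium reagents by twofold magnesium-mediated ortho-formylation of the free phenols (MgCl2, Et3N, paraformaldehyde, MeCN, reflux), which should tolerate the tertiary alcohol, alkyne and alkene, giving 20.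

Step 4. Facial selectivity in the C-protonation may be poor, or proton transfer may leak to the thermodynamic trans lactone. The fallback sets out from 6 and comes back at 10. The trans lactone 6 is converted with MeLi/CeCl3 into the trans hemiketal F4, which is dehydrated (PPTS, 4 Å molecular sieves, toluene) to the 2-methyl-4H-chromene F5, in which C3 is trigonal. F5 is treated with allyltrimethylsilane, BF3·OEt2 and one equivalent of i-PrOH as proton source at −78 °C. Axial protonation of the enol ether anti to the C4 isobutyl group should give the cis-3,4 oxocarbenium ion, which is allylated anti as in step 6 to give 10.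

**Further compounds**

F1 | step 14 | (2R,3S,4R)-2-[(3R)-3-(2-hydroxypropan-2-yl)pent-4-en-1-yl]-2-methyl-5,7-bis(methoxymethoxy)-3-(3-methylidenepent-4-en-1-yl)-4-(2-methylpropyl)chroman-6,8-dicarbaldehyde | C=C[C@H](C(C)(C)O)CC[C@@]1(C)Oc2c(C=O)c(OCOC)c(C=O)c(OCOC)c2[C@H](CC(C)C)[C@@H]1CCC(=C)C=C
F2 | step 14 | 5,7-bis(methoxymethyl) ether of 22 | C=C1/C=C\[C@H](C(C)(C)O)CC[C@@]2(C)Oc3c(C=O)c(OCOC)c(C=O)c(OCOC)c3[C@H](CC(C)C)[C@@H]2CC1
F3 | step 12 | (2R,3S,4R)-3-(but-3-yn-1-yl)-2-[(3R)-3-(2-hydroxypropan-2-yl)pent-4-en-1-yl]-2-methyl-4-(2-methylpropyl)chroman-5,7-diol | C=C[C@H](C(C)(C)O)CC[C@@]1(C)Oc2cc(O)cc(O)c2[C@H](CC(C)C)[C@@H]1CCC#C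
F4 | step 4 | (3R,4R)-2-methyl-5,7-bis(methoxymethoxy)-4-(2-methylpropyl)-3-[4-(trimethylsilyl)but-3-yn-1-yl]chroman-2-ol (C2 epimers) | CC1(O)Oc2cc(OCOC)cc(OCOC)c2[C@H](CC(C)C)[C@H]1CCC#C[Si](C)(C)C
F5 | step 4 | (4R)-2-methyl-5,7-bis(methoxymethoxy)-4-(2-methylpropyl)-3-[4-(trimethylsilyl)but-3-yn-1-yl]-4H-chromene | CC1=C(CCC#C[Si](C)(C)C)[C@@H](CC(C)C)c2c(OCOC)cc(OCOC)cc2O1
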